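## Retrosynthetic overview

1. The target is opened at the lactone aryl C–O bond of its 6-hydroxy-7-methoxycoumarin half (C8a–O1). That leaves an (E)-α-aryloxycinnamic acid with a free phenol para to the C–H that must be oxygenated.
2. The E acid comes from its stable Z isomer by photoisomerisation. The Z acid comes from a Perkin-type condensation of isovanillin with (coumarin-7-yloxy)acetic acid.
3. That acid is cut at its ether O–CH2 bond (the oxygen–carbon bond that becomes the O–C3 link of the target), giving umbelliferone and ethyl bromoacetate.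
4. Ring order: the umbelliferone bicycle is bought intact, the benzene ring of the second coumarin comes from isovanillin, and its pyranone ring is closed last through oxygen.

Assumption: the target has no stereocentre or other stereogenic element, so it exists as a single stereoisomer; the only geometric element in the route is the C=C bond of 7, 8 and 9.

## Route

Step 1
Reactants: 1 umbelliferone (7-hydroxy-2H-chromen-2-one); 2 ethyl bromoacetate
Product: 4 2-[(2-oxo-2H-chromen-7-yl)oxy]acetic acid, via ethyl ester 3 (not isolated)
Conditions: K2CO3, acetone, reflux; filter, evaporate; 1 M NaOH, THF–H2O, 0 °C; HCl to pH 2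
Reagents that add atoms: sodium hydroxide, [Na+].[OH-] (supplies the oxygen of the acid OH)
Why: Williamson ether synthesis (SN2 of the acidic 7-phenoxide on the α-bromo ester) followed by saponification of the activated aryloxyacetate ester, which is much faster than attack on the conjugated coumarin lactone; no stereocentre is formed.

Step 2
Reactants: 4 2-[(2-oxo-2H-chromen-7-yl)oxy]acetic acid; 5 isovanillin (3-hydroxy-4-methoxybenzaldehyde)
Product: 8 (Z)-3-(3-hydroxy-4-methoxyphenyl)-2-[(2-oxo-2H-chromen-7-yl)oxy]prop-2-enoic acid, via isovanillin acetate 6 (not isolated), via O-acetyl acid 7 (not isolated)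
Conditions: Ac2O, Et3N, 120 °C; then H2O, 60 °C; then 1 M NaOH, THF–H2O, 0 °C; HCl to pH 2
Reagents that add atoms: acetic anhydride, CC(=O)OC(C)=O (its acetyl group is carried only by 6 and 7 and is removed again before 8 is isolated)
Why: Perkin–Oglialoro condensation: the mixed-anhydride enolate of 4 adds to the aldehyde and eliminates to the more stable Z alkene (aryl trans to CO2H); the phenolic acetate is saponified in the work-up, and the geometry is not critical because step 3 equilibrates it.

Step 3
Reactants: 8 (Z)-3-(3-hydroxy-4-methoxyphenyl)-2-[(2-oxo-2H-chromen-7-yl)oxy]prop-2-enoic acid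
Product: 11 6-hydroxy-7-methoxy-3-[(2-oxo-2H-chromen-7-yl)oxy]-2H-chromen-2-one (target), via E acid 9 (not isolated), via dienone lactone 10 (not isolated)
Conditions: fac-Ir(ppy)3 (1 mol%), 450 nm LED, degassed MeCN, rt; then dark, HFIP, PhI(OAc)2 (1.05 equiv), 0 °C
Reagents that add atoms: none
Why: Proposed new method: one-pot contra-thermodynamic Z→E photoisomerisation followed by phenol-directed, para-selective dehydrogenative C–O lactonisation. Triplet energy transfer from Ir(ppy)3 (about 55 kcal/mol, below the roughly 62 kcal/mol of the coumarin unit) excites the planar Z acid 8 and enriches the twisted E acid 9, whose CO2H is cis to the aryl ring. PhI(OAc)2 then activates the phenol oxygen by ligand exchange at iodine(III), and the cis-carboxylate attacks the ring carbon para to that oxygen through a six-membered transition state with loss of PhI. The ortho carbon is flanked on both sides, and acetate addition at the methoxy-bearing carbon is expected to be reversible in HFIP. The resulting dienone 10 tautomerises at once to the aromatic phenol 11, and no stereocentre remains. The closest known reaction types are the photocatalytic E→Z isomerisation/oxidative cyclisation of cinnamic acids to coumarins, the iodine(III)-mediated oxidative lactonisation of 3,3-diarylacrylic acids, and the iodine(III) dearomatising para-spirolactonisation of phenols carrying a carboxylic acid side chain; none has been shown for a meta-tethered α-aryloxyacrylic acid closing onto an unsubstituted para C–H of a free phenol.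

## Compound list

1 | umbelliferone (7-hydroxy-2H-chromen-2-one) | O=c1ccc2ccc(O)cc2o1 | starting material
2 | ethyl bromoacetate | CCOC(=O)CBr | starting material
3 | ethyl 2-[(2-oxo-2H-chromen-7-yl)oxy]acetate | CCOC(=O)COc1ccc2ccc(=O)oc2c1 | intermediate
4 | 2-[(2-oxo-2H-chromen-7-yl)oxy]acetic acid | OC(=O)COc1ccc2ccc(=O)oc2c1 | intermediate
5 | isovanillin (3-hydroxy-4-methoxybenzaldehyde) | COc1ccc(C=O)cc1O | starting material
6 | 5-formyl-2-methoxyphenyl acetate (isovanillin acetate) | COc1ccc(C=O)cc1OC(C)=O | intermediate
7 | (Z)-3-(3-acetoxy-4-methoxyphenyl)-2-[(2-oxo-2H-chromen-7-yl)oxy]prop-2-enoic acid | OC(=O)/C(Oc1ccc2ccc(=O)oc2c1)=C/c1ccc(OC)c(OC(C)=O)c1 | intermediate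
8 | (Z)-3-(3-hydroxy-4-methoxyphenyl)-2-[(2-oxo-2H-chromen-7-yl)oxy]prop-2-enoic acid | OC(=O)/C(Oc1ccc2ccc(=O)oc2c1)=C/c1ccc(OC)c(O)c1 | intermediate
9 | (E)-3-(3-hydroxy-4-methoxyphenyl)-2-[(2-oxo-2H-chromen-7-yl)oxy]prop-2-enoic acid | OC(=O)/C(Oc1ccc2ccc(=O)oc2c1)=C\c1ccc(OC)c(O)c1 | intermediate
10 | 7-methoxy-3-[(2-oxo-2H-chromen-7-yl)oxy]-8aH-chromene-2,6-dione (racemic at C8a, transient) | COC1=CC2OC(=O)C(Oc3ccc4ccc(=O)oc4c3)=CC2=CC1=O | intermediate
11 | 6-hydroxy-7-methoxy-3-[(2-oxo-2H-chromen-7-yl)oxy]-2H-chromen-2-one | COc1cc2oc(=O)c(Oc3ccc4ccc(=O)oc4c3)cc2cc1O | target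

## Totals and risks

Total step count: 3. Longest linear sequence: 3 steps (1 → 4 → 8 → 11); isovanillin 5 enters at step 2.

Steps most likely to fail, most risky first:

1. Step 3 (the proposed new method). The photostationary state may not be rich enough in 9, the carboxylate may close at the carbon ortho to the phenol oxygen, or iodine(III) may oxidise the methoxy-bearing carbon to quinone-type products. The fallback uses only known chemistry; it sets out from 5 and 4 and comes back to the route at 11. An Elbs persulfate oxidation of 5 (K2S2O8, aq NaOH, 0 °C to rt) places oxygen para to the phenol and gives potassium 2-formyl-4-hydroxy-5-methoxyphenyl sulfate F4. Hot dilute HCl hydrolyses it to 2,5-dihydroxy-4-methoxybenzaldehyde F5. A classical Perkin coumarin synthesis of F5 with 4 (Ac2O, NaOAc, 150 °C) passes through 2-formyl-5-methoxy-1,4-phenylene diacetate F6 and closes the pyranone by C–C condensation, giving 6-acetoxy-7-methoxy-3-[(2-oxo-2H-chromen-7-yl)oxy]-2H-chromen-2-one F7. Mild acid deacetylation (dilute HCl, aq EtOH, 60 °C) then gives 11.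

2. Step 2. A Perkin condensation of an aryloxyacetic acid with an aldehyde that has no ortho-hydroxyl can be sluggish, and acetic anhydride can condense with the aldehyde itself. The fallback replaces the condensation by an olefination; it sets out from 1, takes up 5, and comes back to the route at 8. Rh2(OAc)4-catalysed O–H insertion of ethyl diazo(diethoxyphosphoryl)acetate into 1 (toluene, 90 °C) gives ethyl 2-(diethoxyphosphoryl)-2-[(2-oxo-2H-chromen-7-yl)oxy]acetate F2 (racemic). Horner–Wadsworth–Emmons reaction with 5 (LiCl, DBU 2.2 equiv, MeCN, rt) gives ethyl (Z)-3-(3-hydroxy-4-methoxyphenyl)-2-[(2-oxo-2H-chromen-7-yl)oxy]prop-2-enoate F3 (a Z/E mixture, Z drawn). Saponification (LiOH, THF–H2O, 0 °C; HCl) gives 8; any 9 formed alongside is equally usable because step 3 equilibrates the pair.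

3. Step 1. Hydroxide may open the coumarin lactone during saponification and re-closure may be incomplete. The fallback avoids hydroxide altogether; it sets out from 1 and comes back to the route at 4. Alkylation of 1 with tert-butyl bromoacetate (K2CO3, DMF, rt) gives tert-butyl 2-[(2-oxo-2H-chromen-7-yl)oxy]acetate F1, which is cleaved by acidolysis (TFA, CH2Cl2, rt) to 4.

## Further compounds

F1 | step 1 | tert-butyl 2-[(2-oxo-2H-chromen-7-yl)oxy]acetate | CC(C)(C)OC(=O)COc1ccc2ccc(=O)oc2c1
F2 | step 2 | ethyl 2-(diethoxyphosphoryl)-2-[(2-oxo-2H-chromen-7-yl)oxy]acetate (racemic) | CCOC(=O)C(Oc1ccc2ccc(=O)oc2c1)P(=O)(OCC)OCC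
F3 | step 2 | ethyl (Z)-3-(3-hydroxy-4-methoxyphenyl)-2-[(2-oxo-2H-chromen-7-yl)oxy]prop-2-enoate | CCOC(=O)/C(Oc1ccc2ccc(=O)oc2c1)=C/c1ccc(OC)c(O)c1
F4 | step 3 | potassium 2-formyl-4-hydroxy-5-methoxyphenyl sulfate | COc1cc(OS(=O)(=O)[O-])c(C=O)cc1O.[K+]
F5 | step 3 | 2,5-dihydroxy-4-methoxybenzaldehyde | COc1cc(O)c(C=O)cc1O
F6 | step 3 | 2-formyl-5-methoxy-1,4-phenylene diacetate | COc1cc(OC(C)=O)c(C=O)cc1OC(C)=O
F7 | step 3 | 6-acetoxy-7-methoxy-3-[(2-oxo-2H-chromen-7-yl)oxy]-2H-chromen-2-one | COc1cc2oc(=O)c(Oc3ccc4ccc(=O)oc4c3)cc2cc1OC(C)=O
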